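The anisole ring is made last. Its two adjacent unsubstituted carbons (arene C5 and C6) are disconnected from C1, which carries the carbinol carbon, and from C4, which carries CH3. What remains is C3, C4, C5 and C6 of a 2-pyrone that already holds the side chain, OMe and CH3. In one operation a thermal Diels–Alder reaction with norbornadiene, followed by loss of CO2 and cyclopentadiene, forms both ring bonds and closes the benzene ring with the 1,2,4 pattern fixed. The precursor is 4-methoxy-6-methyl-2-pyrone bearing at C3 the acetonide-protected tertiary carbinol, reached by bromine–magnesium exchange and addition to 2,2-dimethyl-1,3-dioxan-5-one.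

Key step: step 3

Remark: the target has no stereocentre, because the carbinol carbon carries two identical arms; intermediates 7 and 8 form as stereoisomer mixtures and are drawn without configuration, since all their sp3 ring centres vanish on aromatisation.

Step 1
Reactants: 1 4-methoxy-6-methyl-2H-pyran-2-one
Product: 2 3-bromo-4-methoxy-6-methyl-2H-pyran-2-one
Conditions: NBS (1.05 equiv), MeCN, 0 °C → rt, dark
Reagents that add atoms: N-bromosuccinimide, O=C1CCC(=O)N1Br
Why: Electrophilic bromination (an SEAr-type halogenation of a vinylogous ester) should occur at C3, the β-carbon of the C4 methoxy enol ether and the most nucleophilic ring position, while ionic conditions in the dark leave the 6-methyl group untouched; no stereocentre is formed.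

Step 2
Reactants: 2 3-bromo-4-methoxy-6-methyl-2H-pyran-2-one; 3 2,2-dimethyl-1,3-dioxan-5-one
Product: 5 3-(5-hydroxy-2,2-dimethyl-1,3-dioxan-5-yl)-4-methoxy-6-methyl-2H-pyran-2-one, via pyronylmagnesium chloride 4 (not isolated)
Conditions: i-PrMgCl·LiCl (1.1 equiv), THF, −40 → −20 °C; then LaCl3·2LiCl (1.0 equiv), 3 (1.2 equiv), −40 → 0 °C; sat. aq. NH4Cl
Reagents that add atoms: none
Why: Halogen–magnesium exchange with the turbo-Grignard reagent at the C(sp2)–Br bond flanked by the lactone carbonyl and the methoxy group should give a chelate-stabilised alkenylmagnesium that, unlike an alkyllithium, does not deprotonate the acidic 6-methyl group at this temperature, and LaCl3·2LiCl-promoted Grignard 1,2-addition to the electrophilic, symmetrical ketone 3 then gives the tertiary carbinol without a stereocentre.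

Step 3
Reactants: 5 3-(5-hydroxy-2,2-dimethyl-1,3-dioxan-5-yl)-4-methoxy-6-methyl-2H-pyran-2-one; 6 norbornadiene
Product: 9 5-(2-methoxy-4-methylphenyl)-2,2-dimethyl-1,3-dioxan-5-ol, via bridged lactone cycloadduct 7 (not isolated), via norbornene-fused cyclohexadiene 8 (not isolated)
Conditions: 6 (10 equiv), o-dichlorobenzene, BHT (5 mol%), 2,6-lutidine (10 mol%), sealed pressure tube, 180 °C
Reagents that add atoms: none
Why: A concerted thermal [4+2] cycloaddition joins the pyrone diene (C3=C4–C5=C6) to one strained double bond of norbornadiene to give bridged lactone 7; retro-[4+2] extrusion of CO2 gives cyclohexadiene 8, and a second retro-Diels–Alder reaction expels cyclopentadiene to leave the benzene ring. The closest known reaction type is the benzannulation of 2-pyrones with norbornadiene as an acetylene equivalent (Diels–Alder followed by double retro-Diels–Alder). The benzene ring is closed by intermolecular [4+2] annulation, both new ring bonds (pyrone C3–CH and C6–CH) forming in the cycloaddition itself, so the closure is a cycloaddition and not an end-to-end cyclisation. No stereocentre is created in the product, since the sp3 centres of 7 and 8 arise as mixtures and are all erased on aromatisation. No orientational selectivity is needed, because the dienophile delivers two equivalent CH carbons and the 1,2,4 pattern is fixed by the pyrone substituents; the demand is reactivity at the hindered, donor-substituted C3, which is met by the ring strain and large excess of 6, high temperature, irreversible CO2 loss and the hydrogen bond from the free tertiary hydroxyl to the lactone carbonyl, which lowers the diene LUMO. BHT suppresses radical oligomerisation of 6 and the trace of 2,6-lutidine suppresses acid-promoted acetonide migration, which would in any case converge on the same triol in step 4.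

Step 4
Reactants: 9 5-(2-methoxy-4-methylphenyl)-2,2-dimethyl-1,3-dioxan-5-ol
Product: 10 2-(2-methoxy-4-methylphenyl)propane-1,2,3-triol
Conditions: AcOH/H2O/THF (3:1:1), 40 °C
Reagents that add atoms: none
Why: Acid-catalysed acetal hydrolysis under mild aqueous acetic acid should free both primary hydroxyls, the tertiary benzylic hydroxyl being spared from ionisation because its cation would be destabilised by two β-oxygen substituents; no stereocentre is involved.

Step 5
Reactants: 10 2-(2-methoxy-4-methylphenyl)propane-1,2,3-triol; 11 isobutyryl chloride
Product: 12 2-hydroxy-2-(2-methoxy-4-methylphenyl)propane-1,3-diyl bis(2-methylpropanoate)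
Conditions: 11 (2.2 equiv), pyridine (4 equiv), CH2Cl2, −20 → 0 °C
Reagents that add atoms: none
Why: Nucleophilic acyl substitution (base-mediated esterification with an acid chloride) under kinetic control should acylate only the two primary hydroxyls, since the tertiary hydroxyl flanked by the aryl ring and two CH2O arms does not react with the α-branched acid chloride at low temperature without a nucleophilic catalyst; the product is achiral because the two arms are identical.

Compound list
1 | 4-methoxy-6-methyl-2H-pyran-2-one | COc1cc(C)oc(=O)c1 | starting material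
2 | 3-bromo-4-methoxy-6-methyl-2H-pyran-2-one | COc1cc(C)oc(=O)c1Br | intermediate
3 | 2,2-dimethyl-1,3-dioxan-5-one | CC1(C)OCC(=O)CO1 | starting material
4 | (4-methoxy-6-methyl-2-oxo-2H-pyran-3-yl)magnesium chloride, LiCl complex (pyronylmagnesium chloride, not isolated) | COc1cc(C)oc(=O)c1[Mg]Cl | intermediate
5 | 3-(5-hydroxy-2,2-dimethyl-1,3-dioxan-5-yl)-4-methoxy-6-methyl-2H-pyran-2-one | COc1cc(C)oc(=O)c1C1(O)COC(C)(C)OC1 | intermediate
6 | norbornadiene (bicyclo[2.2.1]hepta-2,5-diene) | C1=CC2C=CC1C2 | starting material
7 | bridged lactone cycloadduct: 4-(5-hydroxy-2,2-dimethyl-1,3-dioxan-5-yl)-5-methoxy-1-methyl-2-oxabicyclo[2.2.2]oct-5-en-3-one fused across C7–C8 to a norbornene unit (stereoisomer mixture, not isolated) | O=C1OC2(C)C=C(OC)C1(C5(O)COC(C)(C)OC5)C3C4C=CC(C4)C23 | intermediate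
8 | norbornene-fused cyclohexadiene: 5-(6-methoxy-8-methyl-1,4,4a,8a-tetrahydro-1,4-methanonaphthalen-5-yl)-2,2-dimethyl-1,3-dioxan-5-ol (stereoisomer mixture, not isolated) | COC1=C(C4(O)COC(C)(C)OC4)C2C3C=CC(C3)C2C(C)=C1 | intermediate
9 | 5-(2-methoxy-4-methylphenyl)-2,2-dimethyl-1,3-dioxan-5-ol | COc1cc(C)ccc1C1(O)COC(C)(C)OC1 | intermediate
10 | 2-(2-methoxy-4-methylphenyl)propane-1,2,3-triol | COc1cc(C)ccc1C(O)(CO)CO | intermediate
11 | isobutyryl chloride (2-methylpropanoyl chloride) | CC(C)C(Cl)=O | starting material
12 | 2-hydroxy-2-(2-methoxy-4-methylphenyl)propane-1,3-diyl bis(2-methylpropanoate) | COc1cc(C)ccc1C(O)(COC(=O)C(C)C)COC(=O)C(C)C | target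

Total step count: 5
Longest linear sequence: 5 steps (1 → 2 → 5 → 9 → 10 → 12)

Steps most likely to fail

1. Step 3. Risk: the cycloaddition may be too slow at the hindered, donor-substituted C3 terminus, so that oligomerisation of the dienophile and slow thermal decomposition of the pyrone take over. Fallback, setting out from 2 (with 6 and 3) and coming back at 9: the cycloaddition is moved forward to the bromide, where C3 carries only a halogen and 3-bromo-2-pyrones react as ambiphilic dienes. Heating 2 with 6 under the conditions of step 3 should give, through the bridged bromolactone cycloadduct F1 and the norbornene-fused bromocyclohexadiene F2, 1-bromo-2-methoxy-4-methylbenzene F3. Bromine–lithium exchange (n-BuLi, THF, −78 °C) then gives (2-methoxy-4-methylphenyl)lithium F4, which adds to ketone 3 (sat. aq. NH4Cl quench) to give 9.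

2. Step 2. Risk: proton transfer may outrun carbonyl addition, the organomagnesium enolising ketone 3 and being lost as debrominated pyrone. Fallback, setting out from 4 and coming back at 10: 4 is added at −78 °C to diethyl oxomalonate (CCOC(=O)C(=O)C(=O)OCC), a very electrophilic ketone without α-hydrogen, to give diethyl 2-hydroxy-2-(4-methoxy-6-methyl-2-oxo-2H-pyran-3-yl)propanedioate F5. Heating F5 with 6 as in step 3 should lead through the malonate-bearing bridged lactone cycloadduct F6 and the malonate-bearing norbornene-fused cyclohexadiene F7 to diethyl 2-hydroxy-2-(2-methoxy-4-methylphenyl)propanedioate F8. Reduction of both esters with LiAlH4 (THF, 0 °C → rt) then gives triol 10.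

3. Step 5. Risk: loss of site selectivity, with acylation either spilling over onto the tertiary hydroxyl or stalling at the monoester. Fallback, setting out from 10 and coming back at 12: lipase-catalysed transesterification with vinyl isobutyrate (CC(C)C(=O)OC=C) and immobilised lipase B from Candida antarctica in MTBE at 40 °C. The enzyme should accept only the primary hydroxyls, and the released enol tautomerises so that the acylation is irreversible; no new compound is made.

Further compounds
F1 | step 3 | bridged bromolactone cycloadduct: 4-bromo-5-methoxy-1-methyl-2-oxabicyclo[2.2.2]oct-5-en-3-one fused across C7–C8 to a norbornene unit (stereoisomer mixture) | O=C1OC2(C)C=C(OC)C1(Br)C3C4C=CC(C4)C23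
F2 | step 3 | norbornene-fused bromocyclohexadiene: 5-bromo-6-methoxy-8-methyl-1,4,4a,8a-tetrahydro-1,4-methanonaphthalene (stereoisomer mixture) | COC1=C(Br)C2C3C=CC(C3)C2C(C)=C1
F3 | step 3 | 1-bromo-2-methoxy-4-methylbenzene | COc1cc(C)ccc1Br
F4 | step 3 | (2-methoxy-4-methylphenyl)lithium | COc1cc(C)ccc1[Li]
F5 | step 2 | diethyl 2-hydroxy-2-(4-methoxy-6-methyl-2-oxo-2H-pyran-3-yl)propanedioate | CCOC(=O)C(O)(C(=O)OCC)c1c(OC)cc(C)oc1=O
F6 | step 2 | malonate-bearing bridged lactone cycloadduct: diethyl 2-hydroxy-2-(5-methoxy-1-methyl-3-oxo-2-oxabicyclo[2.2.2]oct-5-en-4-yl)propanedioate fused across C7–C8 to a norbornene unit (stereoisomer mixture) | O=C1OC2(C)C=C(OC)C1(C(O)(C(=O)OCC)C(=O)OCC)C3C4C=CC(C4)C23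
F7 | step 2 | malonate-bearing norbornene-fused cyclohexadiene: diethyl 2-hydroxy-2-(6-methoxy-8-methyl-1,4,4a,8a-tetrahydro-1,4-methanonaphthalen-5-yl)propanedioate (stereoisomer mixture) | COC1=C(C(O)(C(=O)OCC)C(=O)OCC)C2C3C=CC(C3)C2C(C)=C1
F8 | step 2 | diethyl 2-hydroxy-2-(2-methoxy-4-methylphenyl)propanedioate | CCOC(=O)C(O)(C(=O)OCC)c1ccc(C)cc1OC
F0 | step 5 | none | none
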